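The target is numbered as a germacrane: C4–C5 epoxide, C6–O and C7 lactone fusion, C8 methacrylate, C9 acetate, C1=C10 enoate, C11=C13 exo-methylene. Everything rests on the C7–C8 bond. The unit C8(OH)–C7–C11=C13 is shared by the ten-membered carbocycle and the lactone ring. It is a homoallylic alcohol, the retron of carbonyl allylation with allylic transposition. The precursor is an open chain with the C8 aldehyde and C9 acetate at one end, and the finished epoxide and a 3-(bromomethyl)butenolide at the other. In one operation CrCl2 closes the carbocycle, sets C7 and C8, and shifts the butenolide alkene outward into the α-methylene lactone. The acetate travels as a cyclic orthoacetate.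

Key step: step 12

Remark (numbering): germacrane numbers are used for all intermediates: C1=C10(C14O2Me), C2, C3, C4(CH3)–O–C5, C6(O-lactone), C7, C8, C9, and lactone C11(=C13H2)–C12(=O).

Remark (assumption): 3 is taken as a catalogue compound (otherwise one reduction of dimethyl L-malate with BH3·SMe2 and cat. NaBH4); compounds 4–18 are epimer mixtures at the orthoester carbon (left undefined in the SMILES), are worked up at pH 7 or above, and are chromatographed on Et3N-deactivated silica.

Step 1
Reactants: 1 geranyl acetate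
Product: 2 (2E)-3-methyl-6-oxohex-2-en-1-yl acetate
Conditions: O3 (1.0 equiv), CH2Cl2, −78 °C; Me2S, −78 °C to rt
Reagents that add atoms: ozone [O-][O+]=O
Why: Chemoselective ozonolysis with reductive work-up, in which the electron-rich isopropylidene alkene should react before the alkene deactivated by the allylic acetate, so that the (E)-C4=C5 alkene is kept and C1 is freed as the aldehyde.

Step 2
Reactants: 3 methyl (3S)-3,4-dihydroxybutanoate
Product: 4 methyl 2-[(4S)-2-methoxy-2-methyl-1,3-dioxolan-4-yl]acetate
Conditions: MeC(OMe)3 (1.5 equiv), PPTS (1 mol %), CH2Cl2, rt; Et3N quench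
Reagents that add atoms: trimethyl orthoacetate CC(OC)(OC)OC
Why: Acid-catalysed orthoester exchange masks O8 and O9 in a base-stable five-membered ring that already holds the future acetyl carbon atoms, while the chiral-pool centre C9 (S) is not touched.

Step 3
Reactants: 4 methyl 2-[(4S)-2-methoxy-2-methyl-1,3-dioxolan-4-yl]acetate; 2 (2E)-3-methyl-6-oxohex-2-en-1-yl acetate
Product: 6 methyl (6E)-8-acetoxy-3-hydroxy-6-methyl-2-[(4S)-2-methoxy-2-methyl-1,3-dioxolan-4-yl]oct-6-enoate, via lithium enolate 5 (not isolated)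
Conditions: LiN(iPr)2 (1.05 equiv), THF, −78 °C; 2, −78 °C; pH 7 buffer at −78 °C
Reagents that add atoms: none
Why: Lithium ester-enolate aldol addition forms C10–C1; the aldehyde outruns the acetate, the ring alkoxide on C9 is too poor a nucleofuge to leave at −78 °C, and the new centres at C10 and C1 (mixtures) are erased in step 4.

Step 4
Reactants: 6 methyl (6E)-8-acetoxy-3-hydroxy-6-methyl-2-[(4S)-2-methoxy-2-methyl-1,3-dioxolan-4-yl]oct-6-enoate
Product: 8 methyl (2E,6E)-8-acetoxy-6-methyl-2-[(4S)-2-methoxy-2-methyl-1,3-dioxolan-4-yl]octa-2,6-dienoate, via mesylate 7 (not isolated)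
Conditions: MsCl, Et3N, CH2Cl2, 0 °C; then DBU, 0 °C to rt
Reagents that add atoms: none
Why: Mesylation and E1cB elimination, in which the mesylate leaves far more readily than the C9 oxygen and A(1,3) strain in the ester enolate turns H1 toward the ester, should give the tiglate-type (E)-enoate with C2 cis to C9.

Step 5
Reactants: 8 methyl (2E,6E)-8-acetoxy-6-methyl-2-[(4S)-2-methoxy-2-methyl-1,3-dioxolan-4-yl]octa-2,6-dienoate
Product: 9 methyl (2E,6E)-8-hydroxy-6-methyl-2-[(4S)-2-methoxy-2-methyl-1,3-dioxolan-4-yl]octa-2,6-dienoate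
Conditions: K2CO3 (0.2 equiv), MeOH, 0 °C to rt
Reagents that add atoms: none
Why: Base-catalysed transesterification removes the primary allylic acetate, is degenerate at the methyl ester and at the orthoester methoxy group, and leaves the hindered enoate alone.

Step 6
Reactants: 9 methyl (2E,6E)-8-hydroxy-6-methyl-2-[(4S)-2-methoxy-2-methyl-1,3-dioxolan-4-yl]octa-2,6-dienoate
Product: 10 methyl (2E,6E)-6-methyl-8-oxo-2-[(4S)-2-methoxy-2-methyl-1,3-dioxolan-4-yl]octa-2,6-dienoate
Conditions: MnO2 (20 equiv), CH2Cl2, rt
Reagents that add atoms: none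
Why: Allylic alcohol oxidation with MnO2 is neutral and heterogeneous, so the (E)-enal geometry and the orthoester should survive.

Step 7
Reactants: 10 methyl (2E,6E)-6-methyl-8-oxo-2-[(4S)-2-methoxy-2-methyl-1,3-dioxolan-4-yl]octa-2,6-dienoate; 11 1-hexyne
Product: 15 methyl (2E)-5-{(2R,3R)-3-[(1S,2E)-1-hydroxyhept-2-en-1-yl]-2-methyloxiran-2-yl}-2-[(4S)-2-methoxy-2-methyl-1,3-dioxolan-4-yl]pent-2-enoate, via hexenylborane 12 (not isolated), via hexenylzinc 13 (not isolated), via zinc alkoxide 14 (not isolated)
Conditions: 11, Cy2BH, toluene, 0 °C to rt; Me2Zn, (2S)-(−)-3-exo-morpholinoisoborneol [(−)-MIB, 5 mol %], −78 °C; 10, −10 °C; then Ti(OiPr)4 (20 mol %), tBuOOH (decane), 0 °C; aq NaHCO3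
Reagents that add atoms: tert-butyl hydroperoxide CC(C)(C)OO
Why: One-pot catalytic asymmetric alkenylzinc addition to an enal followed by titanium-catalysed alkoxide-directed epoxidation of the bis-allylic alkoxide: the amino-alcohol ligand sets C6 (S), and the alkoxide then delivers oxygen to the more electron-rich trisubstituted C4=C5 alkene on the face fixed by A(1,3) strain between H6 and the cis C4 methyl group, which gives the threo (4R,5R,6S) array.

Step 8
Reactants: 15 methyl (2E)-5-{(2R,3R)-3-[(1S,2E)-1-hydroxyhept-2-en-1-yl]-2-methyloxiran-2-yl}-2-[(4S)-2-methoxy-2-methyl-1,3-dioxolan-4-yl]pent-2-enoate; 16 2-(bromomethyl)acrylic acid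
Product: 17 the O6 2-(bromomethyl)acrylate ester of 15
Conditions: DCC (1.3 equiv), DMAP (5 mol %), CH2Cl2, 0 °C, slow addition of 16
Reagents that add atoms: none
Why: Steglich esterification acylates O6 with retention at C6 and brings in C11, C12, C13 and the bromide, and the free acid concentration stays low enough to spare the orthoester.

Step 9
Reactants: 17 the O6 2-(bromomethyl)acrylate ester of 15
Product: 18 methyl (2E)-5-{(2R,3R)-3-[(2S)-4-(bromomethyl)-5-oxo-2,5-dihydrofuran-2-yl]-2-methyloxiran-2-yl}-2-[(4S)-2-methoxy-2-methyl-1,3-dioxolan-4-yl]pent-2-enoate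
Conditions: second-generation Hoveyda–Grubbs catalyst (10 mol %), toluene, 80 °C
Reagents that add atoms: none
Why: Ring-closing metathesis of an acrylate ester of an allylic alcohol closes the five-membered butenolide (C7=C11) with loss of 1-hexene, while the trisubstituted enoate is inert and C6 is not touched.

Step 10
Reactants: 18 methyl (2E)-5-{(2R,3R)-3-[(2S)-4-(bromomethyl)-5-oxo-2,5-dihydrofuran-2-yl]-2-methyloxiran-2-yl}-2-[(4S)-2-methoxy-2-methyl-1,3-dioxolan-4-yl]pent-2-enoate
Product: 19 methyl (2E)-2-[(1S)-1-acetoxy-2-hydroxyethyl]-5-{(2R,3R)-3-[(2S)-4-(bromomethyl)-5-oxo-2,5-dihydrofuran-2-yl]-2-methyloxiran-2-yl}pent-2-enoate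
Conditions: AcOH/H2O (4:1), THF, 0 °C, 15 min; cold NaHCO3 wash
Reagents that add atoms: water O
Why: Regioselective monoacylation of a 1,2-diol through its cyclic orthoester: the hemiorthoester should collapse with release of the less hindered primary O8, so the acetyl group stays on O9 under conditions too mild to open the epoxide.

Step 11
Reactants: 19 methyl (2E)-2-[(1S)-1-acetoxy-2-hydroxyethyl]-5-{(2R,3R)-3-[(2S)-4-(bromomethyl)-5-oxo-2,5-dihydrofuran-2-yl]-2-methyloxiran-2-yl}pent-2-enoate
Product: 20 methyl (2E)-2-[(1S)-1-acetoxy-2-oxoethyl]-5-{(2R,3R)-3-[(2S)-4-(bromomethyl)-5-oxo-2,5-dihydrofuran-2-yl]-2-methyloxiran-2-yl}pent-2-enoate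
Conditions: Dess–Martin periodinane (1.3 equiv), CH2Cl2, 0 °C, run at once on fresh 19; product used crude
Reagents that add atoms: none
Why: Dess–Martin oxidation is fast and base-free, so C8–OH becomes the aldehyde before it can lactonise onto C14 or accept the acetyl group, and C9 is not epimerised.

Step 12
Reactants: 20 methyl (2E)-2-[(1S)-1-acetoxy-2-oxoethyl]-5-{(2R,3R)-3-[(2S)-4-(bromomethyl)-5-oxo-2,5-dihydrofuran-2-yl]-2-methyloxiran-2-yl}pent-2-enoate
Product: 22 methyl (1(10)E,4R,5R,6S,7R,8R,9S)-9-acetoxy-4,5-epoxy-8-hydroxy-12-oxogermacra-1(10),11(13)-dien-12,6-olid-14-oate, via allylchromium 21 (not isolated)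
Conditions: CrCl2 (10 equiv), 4 Å MS, THF/DMF (10:1), rt; 20 added by syringe pump to 0.002 M; water work-up
Reagents that add atoms: none
Why: CrCl2 reduces only the allylic C–Br bond (two one-electron transfers) to allylchromium 21, whose γ-carbon C7 adds to the C8 aldehyde through a closed six-membered chair (Cr, O, C8, C7, C11, C13) with allylic transposition, so that the C7=C11 butenolide alkene becomes the C11=C13 exo-methylene group. The closest known reaction types are the intramolecular Nozaki–Hiyama–Kishi allylation used for medium and large carbocycles and the Barbier or chromium allylation of aldehydes with 3-(bromomethyl)furan-2(5H)-ones. The ten-membered ring closes in a 10-exo-trig mode at the carbonyl carbon (SE2' at the allyl unit), while the lactone and epoxide rings already stand and only look on. C7 is set by attack on the butenolide face anti to the C5 substituent on C6 (trans-fused lactone); C8 is set by the chair, in which the ring-locked (E)-type allylmetal puts C6 and C9 equatorial (7,8-anti), and the polar Felkin–Anh preference of the C9-acetoxy aldehyde (8,9-anti) points the same way, so all three controls are matched. The step needs γ- over α-attack (ten- against twelve-membered ring), which the cyclic transition state secures, and cyclisation over oligomerisation, which high dilution and the chain fold imposed by the cis C1=C10 alkene and the trans epoxide secure. Esters, enoate and epoxide are inert to divalent chromium under these conditions.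

Step 13
Reactants: 22 methyl (1(10)E,4R,5R,6S,7R,8R,9S)-9-acetoxy-4,5-epoxy-8-hydroxy-12-oxogermacra-1(10),11(13)-dien-12,6-olid-14-oate
Product: 23 the target CNP0153978.4 (the 8-O-methacrylate of 22)
Conditions: methacrylic anhydride (3 equiv), Et3N, DMAP (0.2 equiv), CH2Cl2, 0 °C to rt
Reagents that add atoms: methacrylic anhydride CC(=C)C(=O)OC(=O)C(C)=C
Why: DMAP-catalysed acyl transfer esterifies the only free hydroxyl group (O8) with retention at C8 and should be fast enough to pre-empt acetyl migration.

Compound list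
1 | geranyl acetate | CC(C)=CCC/C(C)=C/COC(C)=O | starting material
2 | (2E)-3-methyl-6-oxohex-2-en-1-yl acetate | O=CCC/C(C)=C/COC(C)=O | intermediate
3 | methyl (3S)-3,4-dihydroxybutanoate | COC(=O)C[C@H](O)CO | starting material
4 | methyl 2-[(4S)-2-methoxy-2-methyl-1,3-dioxolan-4-yl]acetate | COC(=O)C[C@H]1COC(C)(OC)O1 | intermediate
5 | lithium enolate of 4 | COC(=C[C@H]1COC(C)(OC)O1)O[Li] | intermediate
6 | aldol adduct (mixture at C10 and C1) | COC(=O)C(C(O)CC/C(C)=C/COC(C)=O)[C@H]1COC(C)(OC)O1 | intermediate
7 | C1 mesylate of 6 | COC(=O)C(C(CC/C(C)=C/COC(C)=O)OS(C)(=O)=O)[C@H]1COC(C)(OC)O1 | intermediate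
8 | (2E,6E)-dienoate with C6 acetate | CC(=O)OC/C=C(\C)CC/C=C(/C(=O)OC)[C@H]1COC(C)(OC)O1 | intermediate
9 | C6 allylic alcohol | OC/C=C(\C)CC/C=C(/C(=O)OC)[C@H]1COC(C)(OC)O1 | intermediate
10 | C6 enal | O=C/C=C(\C)CC/C=C(/C(=O)OC)[C@H]1COC(C)(OC)O1 | intermediate
11 | 1-hexyne | CCCCC#C | starting material
12 | (E)-hex-1-enyl(dicyclohexyl)borane | CCCC/C=C/B(C1CCCCC1)C1CCCCC1 | intermediate
13 | (E)-hex-1-enyl(methyl)zinc | CCCC/C=C/[Zn]C | intermediate
14 | methylzinc alkoxide of the (6S) bis-allylic alcohol | CCCC/C=C/[C@H](O[Zn]C)/C=C(\C)CC/C=C(/C(=O)OC)[C@H]1COC(C)(OC)O1 | intermediate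
15 | (4R,5R,6S) epoxy alcohol | CCCC/C=C/[C@H](O)[C@H]1O[C@]1(C)CC/C=C(/C(=O)OC)[C@H]1COC(C)(OC)O1 | intermediate
16 | 2-(bromomethyl)acrylic acid | OC(=O)C(=C)CBr | starting material
17 | O6 2-(bromomethyl)acrylate of 15 | CCCC/C=C/[C@H](OC(=O)C(=C)CBr)[C@H]1O[C@]1(C)CC/C=C(/C(=O)OC)[C@H]1COC(C)(OC)O1 | intermediate
18 | 3-(bromomethyl)butenolide with orthoacetate | BrCC1=C[C@H](OC1=O)[C@H]2O[C@]2(C)CC/C=C(/C(=O)OC)[C@H]3COC(C)(OC)O3 | intermediate
19 | C9 acetate with free C8 alcohol | BrCC1=C[C@H](OC1=O)[C@H]2O[C@]2(C)CC/C=C(/C(=O)OC)[C@H](OC(C)=O)CO | intermediate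
20 | C8 aldehyde (open-chain precursor) | BrCC1=C[C@H](OC1=O)[C@H]2O[C@]2(C)CC/C=C(/C(=O)OC)[C@H](OC(C)=O)C=O | intermediate
21 | allylchromium dichloride from 20 | Cl[Cr](Cl)CC1=C[C@H](OC1=O)[C@H]2O[C@]2(C)CC/C=C(/C(=O)OC)[C@H](OC(C)=O)C=O | intermediate
22 | macrocyclic C8 alcohol | O[C@@H]1[C@H]2C(=C)C(=O)O[C@@H]2[C@H]2O[C@]2(C)CC/C=C(/C(=O)OC)[C@@H]1OC(C)=O | intermediate
23 | CNP0153978.4 | C=C(C)C(=O)O[C@@H]1[C@H]2C(=C)C(=O)O[C@@H]2[C@H]2O[C@]2(C)CC/C=C(/C(=O)OC)[C@@H]1OC(C)=O | target

Total step count: 13. Longest linear sequence: 12 (steps 1 and 3–13, or equally steps 2–13).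

Steps most likely to fail

Step 12. Ring closure may lose to intermolecular coupling. The aldehyde may reach the butenolide face syn to C5. The acetyl group may also wander from O9 to the fresh metal alkoxide on O8. The fallback replaces the reducing metal by an intramolecular allylboration and sets out from 18. Allylic borylation of 18 (B2pin2, cat. Pd2(dba)3, toluene) gives the pinacol allylboronate F1. The orthoester opening of step 10 gives the hydroxy acetate F2, and Dess–Martin oxidation gives the boronate aldehyde F3. F3 is warmed at high dilution in toluene, so that C7 adds to C8 through the tighter boron chair. The resulting borate ester is not nucleophilic enough to take up the acetyl group. Mild aqueous work-up returns to the route at 22.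

Step 3 (together with step 4). The enolate may lose the C9 oxygen by β-elimination before it meets the aldehyde, and the later elimination may show poor alkene geometry. The fallback uses an alkoxide-protected dianion and a Stobbe-type ring opening, and sets out from 2.
- The dilithio dianion of dimethyl (S)-malate (COC(=O)C[C@H](O)C(=O)OC, LiN(SiMe3)2, 2.1 equiv, THF, −78 °C) adds to 2.
- On warming, the C1 alkoxide closes onto the C8 ester to give the hydroxy lactone F4.
- DBU opens F4 by E1cB with the carboxylate as the only possible leaving group, giving the (E)-half-ester F5.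
- BH3·SMe2 reduces only the free acid to the diol F6.
- MeC(OMe)3 with cat. PPTS returns to the route at 8.

Step 7. Enantioselectivity of the alkenylzinc addition may erode on this functionalised enal, and the directed epoxidation may show poor facial or alkene selectivity. The fallback separates the two events under reagent control and sets out from 9. Katsuki–Sharpless epoxidation (Ti(OiPr)4, D-(−)-diisopropyl tartrate, tBuOOH, 4 Å MS, CH2Cl2, −20 °C) gives the epoxy alcohol F7. Parikh–Doering oxidation gives the epoxy aldehyde F8. Addition of 13 under (−)-MIB catalysis then sets C6 and returns to the route at 15.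

Further compounds
F1 | step 12 | pinacol allylboronate of the butenolide with orthoacetate | CC1(C)OB(CC2=C[C@H](OC2=O)[C@H]3O[C@]3(C)CC/C=C(/C(=O)OC)[C@H]4COC(C)(OC)O4)OC1(C)C
F2 | step 12 | allylboronate with C9 acetate and free C8 alcohol | CC1(C)OB(CC2=C[C@H](OC2=O)[C@H]3O[C@]3(C)CC/C=C(/C(=O)OC)[C@H](OC(C)=O)CO)OC1(C)C
F3 | step 12 | allylboronate C8 aldehyde | CC1(C)OB(CC2=C[C@H](OC2=O)[C@H]3O[C@]3(C)CC/C=C(/C(=O)OC)[C@H](OC(C)=O)C=O)OC1(C)C
F4 | step 3 | C9-hydroxy C10-carbomethoxy γ-lactone (C1–O to C8, mixture at C10 and C1) | COC(=O)C1C(CC/C(C)=C/COC(C)=O)OC(=O)[C@H]1O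
F5 | step 3 | (E)-alkylidene malic acid C14 methyl half-ester | CC(=O)OC/C=C(\C)CC/C=C(/C(=O)OC)[C@H](O)C(=O)O
F6 | step 3 | C8,C9 diol of the dienoate | CC(=O)OC/C=C(\C)CC/C=C(/C(=O)OC)[C@H](O)CO
F7 | step 7 | (4R,5R) epoxy alcohol with primary C6 hydroxyl | OC[C@H]1O[C@]1(C)CC/C=C(/C(=O)OC)[C@H]1COC(C)(OC)O1
F8 | step 7 | epoxy aldehyde at C6 with the same spatial arrangement | O=C[C@H]1O[C@]1(C)CC/C=C(/C(=O)OC)[C@H]1COC(C)(OC)O1
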